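Ring numbering used throughout: C1 ketone, C2 (bears C7H2OH), C3 (=CH), C4 (O-propanoyl), C5 (isopropyl), C6 (O-hydroxytigloyl). The retrosynthesis cuts the acyl C–O bonds at O6 and O4 (the latter with inversion at C4), then the ring bond C5–C6, then C1–C2 and C3–C4 of the open chain.
Enabling feature: in the cyclohexenone ring C1–C6 the carbinol C6 lies between the C1 ketone and the isopropyl-bearing C5. C6 can therefore enter as the aldehyde of a 2-oxoaldehyde (C1/C6) and C5 as the inner carbon of a C5=C(CH3)2 unit that donates an allylic hydrogen, while the C2=C3 bond, Z in the open chain, holds C1 and C4 on one side.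
Forward: 3-methylbut-2-enal and a silyl propargyl ether are joined at C3–C4, the alkyne becomes a (Z)-alkenyl iodide, a glycolaldehyde ether is attached at C1–C2, and two oxidations give the 2-oxoaldehyde. The only ring then closes at C5–C6 by a carbonyl-ene reaction, followed by hydrogenation, acylation of O6, inversion with propanoylation at C4, and desilylation.
Stereochemistry: C4 comes from a ligand-controlled zinc alkynylation. C5 and C6 come from C4 in the ene transition state (allylic 1,3-strain, all-equatorial chair: 4,5-trans, 5,6-trans), and C4 is then inverted by a Mitsunobu reaction to the 4,5-cis target. The C2=C3 geometry comes from directed trans-hydroalumination and the side-chain E geometry from a stabilised Wittig reagent.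

Key step: step 8

Assumption: the (R,R) antipode of ProPhenol is taken to deliver the 4S carbinol 4; if the sense of induction proves opposite, the (S,S) ligand is used and nothing else changes (configuration to be checked on the Mosher esters of 4).
Assumption: the silyl ethers 2 and 15 are taken as purchasable building blocks.
Remark: labels C1–C7, O4 and O6 always mean the target numbering above; systematic names of open-chain compounds use their own locants.

Step 1
Reactants: 1 3-methylbut-2-enal; 2 tert-butyl(diphenyl)(prop-2-yn-1-yloxy)silane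
Product: 4 (4S)-1-{[tert-butyl(diphenyl)silyl]oxy}-6-methylhept-5-en-2-yn-4-ol, via methylzinc acetylide 3 (not isolated)
Conditions: 2, Me2Zn, (R,R)-ProPhenol (10 mol %), Ph3P=O (20 mol %), toluene, 0 °C; then 1, 0 to 4 °C
Reagents that add atoms: none
Why: Catalytic asymmetric alkynylation of an aldehyde, in which the zinc acetylide adds 1,2 to the enal inside the chiral pocket of the catalyst formed from Me2Zn and ProPhenol, a system established for α,β-unsaturated aldehydes, so that one aldehyde face is selected and C4 is set as S.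

Step 2
Reactants: 4 (4S)-1-{[tert-butyl(diphenyl)silyl]oxy}-6-methylhept-5-en-2-yn-4-ol
Product: 6 (2Z,4S)-1-{[tert-butyl(diphenyl)silyl]oxy}-2-iodo-6-methylhepta-2,5-dien-4-ol, via cyclic alkenylalanate 5 (not isolated)
Conditions: NaAlH2(OCH2CH2OMe)2, THF, 0 °C to rt; then I2, THF, −78 °C
Reagents that add atoms: iodine, II
Why: Hydroxyl-directed trans-hydroalumination of a propargylic alcohol followed by iodinolysis, in which the aluminium alkoxide delivers hydride to the proximal alkyne carbon C3 and aluminium ends on C2 in a five-membered ring, so that iodine replaces aluminium with retention and stands cis to C4 (Z), the silylated oxygen at C7 being unable to direct.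

Step 3
Reactants: 6 (2Z,4S)-1-{[tert-butyl(diphenyl)silyl]oxy}-2-iodo-6-methylhepta-2,5-dien-4-ol
Product: 7 tert-butyl{[(2Z,4S)-2-iodo-6-methyl-4-[(triethylsilyl)oxy]hepta-2,5-dien-1-yl]oxy}diphenylsilane
Conditions: Et3SiCl, imidazole, CH2Cl2, 0 °C
Reagents that add atoms: chlorotriethylsilane, CC[Si](Cl)(CC)CC
Why: Standard silylation of a secondary alcohol under mild base, which spares the acid-sensitive doubly allylic carbinol and the alkenyl iodide and installs a group that can later be removed in the presence of the tert-butyldiphenylsilyl ethers.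

Step 4
Reactants: 7 tert-butyl{[(2Z,4S)-2-iodo-6-methyl-4-[(triethylsilyl)oxy]hepta-2,5-dien-1-yl]oxy}diphenylsilane; 8 2-[(4-methoxyphenyl)methoxy]acetaldehyde
Product: 9 (3Z,5S)-3-({[tert-butyl(diphenyl)silyl]oxy}methyl)-1-[(4-methoxyphenyl)methoxy]-7-methyl-5-[(triethylsilyl)oxy]octa-3,6-dien-2-ol (both C2 epimers)
Conditions: CrCl2, NiCl2 (cat.), DMSO, rt
Reagents that add atoms: none
Why: Nozaki–Hiyama–Kishi coupling, a nickel-catalysed, CrCl2-mediated addition of an alkenyl iodide to an aldehyde that keeps the geometry of the trisubstituted alkene and tolerates both silyl ethers; the new carbinol (C1) may form as an epimer mixture because it is oxidised in the next step.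

Step 5
Reactants: 9 (3Z,5S)-3-({[tert-butyl(diphenyl)silyl]oxy}methyl)-1-[(4-methoxyphenyl)methoxy]-7-methyl-5-[(triethylsilyl)oxy]octa-3,6-dien-2-ol
Product: 10 (3Z,5S)-3-({[tert-butyl(diphenyl)silyl]oxy}methyl)-1-[(4-methoxyphenyl)methoxy]-7-methyl-5-[(triethylsilyl)oxy]octa-3,6-dien-2-one
Conditions: Dess–Martin periodinane, pyridine, CH2Cl2, 0 °C
Reagents that add atoms: none
Why: Dess–Martin oxidation of an allylic alcohol to the enone under pyridine buffering, conditions that should neither isomerise the Z double bond nor cleave the silyl and benzyl ethers.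

Step 6
Reactants: 10 (3Z,5S)-3-({[tert-butyl(diphenyl)silyl]oxy}methyl)-1-[(4-methoxyphenyl)methoxy]-7-methyl-5-[(triethylsilyl)oxy]octa-3,6-dien-2-one
Product: 11 (3Z,5S)-3-({[tert-butyl(diphenyl)silyl]oxy}methyl)-1-hydroxy-7-methyl-5-[(triethylsilyl)oxy]octa-3,6-dien-2-one
Conditions: DDQ, CH2Cl2/aq. NaH2PO4–Na2HPO4 (pH 7), 0 °C
Reagents that add atoms: none
Why: Oxidative cleavage of a 4-methoxybenzyl ether by DDQ (benzylic hydride abstraction, then hydrolysis of the hemiacetal) in a buffered two-phase medium that spares silyl ethers, the doubly allylic C4–H being deactivated toward hydride loss by the adjacent electron-poor enone.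

Step 7
Reactants: 11 (3Z,5S)-3-({[tert-butyl(diphenyl)silyl]oxy}methyl)-1-hydroxy-7-methyl-5-[(triethylsilyl)oxy]octa-3,6-dien-2-one
Product: 12 (3Z,5S)-3-({[tert-butyl(diphenyl)silyl]oxy}methyl)-7-methyl-2-oxo-5-[(triethylsilyl)oxy]octa-3,6-dienal
Conditions: Dess–Martin periodinane, pyridine, dry CH2Cl2, 0 °C; pentane, filtration through Celite, used at once
Reagents that add atoms: none
Why: Dess–Martin oxidation of a primary α-hydroxy ketone to the 2-oxoaldehyde, a known mild entry to glyoxal-type compounds, with a non-aqueous work-up so that the electrophilic aldehyde is not converted into its hydrate before cyclisation.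

Step 8
Reactants: 12 (3Z,5S)-3-({[tert-butyl(diphenyl)silyl]oxy}methyl)-7-methyl-2-oxo-5-[(triethylsilyl)oxy]octa-3,6-dienal
Product: 13 (4R,5R,6R)-2-({[tert-butyl(diphenyl)silyl]oxy}methyl)-6-hydroxy-5-(prop-1-en-2-yl)-4-[(triethylsilyl)oxy]cyclohex-2-en-1-one (4,5-trans; 5,6-trans; C4 epimeric to the target)
Conditions: ZnBr2, 4 Å molecular sieves, CH2Cl2, −40 to 0 °C
Reagents that add atoms: none
Why: Proposed new method: ZnBr2 binds the C1 and C6 carbonyl oxygens of the 2-oxoaldehyde, the C5=C(CH3)2 π bond attacks the activated aldehyde carbon C6 and a hydrogen of one of its methyl groups passes to O6 through a six-membered cyclic array (concerted but asynchronous intramolecular carbonyl-ene reaction), which forms the C5–C6 bond, the C6 carbinol and the isopropenyl group; the closest known reactions are the ZnBr2-promoted cyclisation of citronellal to isopulegol and the Lewis-acid-promoted ene additions of glyoxylates and aryl glyoxals, and what has no direct precedent is a 2-oxoaldehyde enophile tethered through a (Z)-enone. The cyclohexenone ring C1–C6 closes in the 6-exo mode with respect to both reacting π bonds (O6 and the isopropylidene carbon stay outside the ring), the Z geometry of C2=C3 holding C1 and C4 cis so that C6 and C5 can meet. C5 is controlled by the C4 stereocentre through allylic 1,3-strain: C4–H lies near the plane of the trisubstituted alkene beside its cis methyl group, the tether occupies one face and the silyloxy group the other, and bond formation on the tether face places the C5 substituent trans to O4. C6 is controlled by the chair-like transition state, in which the zinc-bridged O6 eclipses the C1 carbonyl and is therefore pseudo-equatorial, as is the isopropylidene unit, which gives the 5,6-trans carbinol. The step needs site selectivity (only the aldehyde, the most electrophilic carbonyl, can reach C5 in a six-membered array, and the electron-poor C2=C3 bond is no ene donor) and diastereoselectivity at C5 and C6 relative to C4, both supplied by the substrate as described; the mild Lewis acid and low temperature are chosen so that the doubly allylic silyl ether at C4 is not ionised.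

Step 9
Reactants: 13 (4R,5R,6R)-2-({[tert-butyl(diphenyl)silyl]oxy}methyl)-6-hydroxy-5-(prop-1-en-2-yl)-4-[(triethylsilyl)oxy]cyclohex-2-en-1-one
Product: 14 (4R,5R,6R)-2-({[tert-butyl(diphenyl)silyl]oxy}methyl)-6-hydroxy-5-isopropyl-4-[(triethylsilyl)oxy]cyclohex-2-en-1-one
Conditions: H2 (1 atm), RhCl(PPh3)3 (cat.), benzene, rt
Reagents that add atoms: none
Why: Homogeneous hydrogenation with RhCl(PPh3)3, which reduces an unhindered 1,1-disubstituted alkene and leaves a trisubstituted conjugated enone untouched (as in the reduction of carvone to carvotanacetone), and which creates no stereocentre.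

Step 10
Reactants: 15 2-{[tert-butyl(diphenyl)silyl]oxy}acetaldehyde; 16 ethyl 2-(triphenylphosphoranylidene)propanoate
Product: 17 ethyl (2E)-4-{[tert-butyl(diphenyl)silyl]oxy}-2-methylbut-2-enoate
Conditions: CH2Cl2, rt
Reagents that add atoms: none
Why: Wittig olefination with a stabilised α-methyl ylide, which should give the trisubstituted enoate with the E geometry required for the hydroxytiglate unit.

Step 11
Reactants: 17 ethyl (2E)-4-{[tert-butyl(diphenyl)silyl]oxy}-2-methylbut-2-enoate
Product: 18 (2E)-4-{[tert-butyl(diphenyl)silyl]oxy}-2-methylbut-2-enoic acid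
Conditions: LiOH, THF/MeOH/H2O, rt; then aq. HCl to pH 3, 0 °C
Reagents that add atoms: lithium hydroxide (its oxygen ends in the carboxyl group), [Li+].[OH-]
Why: Saponification of an ethyl ester by acyl–oxygen cleavage with LiOH, conditions under which the tert-butyldiphenylsilyl ether and the E double bond should persist.

Step 12
Reactants: 14 (4R,5R,6R)-2-({[tert-butyl(diphenyl)silyl]oxy}methyl)-6-hydroxy-5-isopropyl-4-[(triethylsilyl)oxy]cyclohex-2-en-1-one; 18 (2E)-4-{[tert-butyl(diphenyl)silyl]oxy}-2-methylbut-2-enoic acid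
Product: 20 (4R,5R,6R)-2-({[tert-butyl(diphenyl)silyl]oxy}methyl)-6-{[(2E)-4-{[tert-butyl(diphenyl)silyl]oxy}-2-methylbut-2-enoyl]oxy}-5-isopropyl-4-[(triethylsilyl)oxy]cyclohex-2-en-1-one, via mixed anhydride 19 (not isolated)
Conditions: 18, 2,4,6-trichlorobenzoyl chloride, Et3N, toluene, rt; then 14, DMAP, toluene, rt
Reagents that add atoms: none
Why: Yamaguchi esterification, in which DMAP attacks the less hindered enoyl carbonyl of the mixed anhydride and the resulting acylpyridinium acylates the hindered secondary C6 hydroxyl without breaking a bond at C6, whose equatorial arrangement is also the thermodynamically preferred one.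

Step 13
Reactants: 20 (4R,5R,6R)-2-({[tert-butyl(diphenyl)silyl]oxy}methyl)-6-{[(2E)-4-{[tert-butyl(diphenyl)silyl]oxy}-2-methylbut-2-enoyl]oxy}-5-isopropyl-4-[(triethylsilyl)oxy]cyclohex-2-en-1-one
Product: 21 (4R,5S,6R)-2-({[tert-butyl(diphenyl)silyl]oxy}methyl)-6-{[(2E)-4-{[tert-butyl(diphenyl)silyl]oxy}-2-methylbut-2-enoyl]oxy}-4-hydroxy-5-isopropylcyclohex-2-en-1-one
Conditions: PPTS (cat.), MeOH/CH2Cl2, 0 °C
Reagents that add atoms: none
Why: Mild acid-catalysed methanolysis of a triethylsilyl ether, selective because the two primary tert-butyldiphenylsilyl ethers are far more stable to acid and the esters do not transesterify under these conditions.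

Step 14
Reactants: 21 (4R,5S,6R)-2-({[tert-butyl(diphenyl)silyl]oxy}methyl)-6-{[(2E)-4-{[tert-butyl(diphenyl)silyl]oxy}-2-methylbut-2-enoyl]oxy}-4-hydroxy-5-isopropylcyclohex-2-en-1-one; 22 propanoic acid
Product: 23 (4S,5S,6R)-2-({[tert-butyl(diphenyl)silyl]oxy}methyl)-6-{[(2E)-4-{[tert-butyl(diphenyl)silyl]oxy}-2-methylbut-2-enoyl]oxy}-5-isopropyl-4-(propanoyloxy)cyclohex-2-en-1-one
Conditions: Ph3P, DIAD, THF, 0 °C to rt
Reagents that add atoms: none
Why: Mitsunobu reaction, in which the C4 hydroxyl is activated at phosphorus and displaced by propanoate in an SN2 process with inversion to give the 4,5-cis ester, SN2′ attack being blocked at the fully substituted enone carbon C2 and elimination disfavoured because no C5–H is antiperiplanar to the leaving group.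

Step 15
Reactants: 23 (4S,5S,6R)-2-({[tert-butyl(diphenyl)silyl]oxy}methyl)-6-{[(2E)-4-{[tert-butyl(diphenyl)silyl]oxy}-2-methylbut-2-enoyl]oxy}-5-isopropyl-4-(propanoyloxy)cyclohex-2-en-1-one
Product: 24 (4S,5S,6R)-2-(hydroxymethyl)-6-{[(2E)-4-hydroxy-2-methylbut-2-enoyl]oxy}-5-isopropyl-4-(propanoyloxy)cyclohex-2-en-1-one (CNP0285949.1)
Conditions: HF·pyridine, pyridine, THF, 0 °C to rt
Reagents that add atoms: none
Why: Fluoride-mediated cleavage of both primary silyl ethers with buffered HF·pyridine, a weakly acidic medium that should avoid the acyl migration, elimination or ester cleavage that basic fluoride sources could cause.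

Compound list
1 | 3-methylbut-2-enal | CC(C)=CC=O | starting material
2 | tert-butyl(diphenyl)(prop-2-yn-1-yloxy)silane | C#CCO[Si](c1ccccc1)(c1ccccc1)C(C)(C)C | starting material
3 | methylzinc acetylide of 2 (not isolated) | C[Zn]C#CCO[Si](c1ccccc1)(c1ccccc1)C(C)(C)C | intermediate
4 | (4S)-1-{[tert-butyl(diphenyl)silyl]oxy}-6-methylhept-5-en-2-yn-4-ol | O[C@@H](C=C(C)C)C#CCO[Si](c1ccccc1)(c1ccccc1)C(C)(C)C | intermediate
5 | sodium salt of the cyclic alkenylalanate (five-membered ring Al–O–C4–C3=C2, two 2-methoxyethoxy groups on Al; not isolated) | [Na+].COCCO[Al-]1(OCCOC)O[C@@H](C=C(C)C)C=C1CO[Si](c2ccccc2)(c2ccccc2)C(C)(C)C | intermediate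
6 | (2Z,4S)-1-{[tert-butyl(diphenyl)silyl]oxy}-2-iodo-6-methylhepta-2,5-dien-4-ol | O[C@@H](C=C(C)C)/C=C(\I)CO[Si](c1ccccc1)(c1ccccc1)C(C)(C)C | intermediate
7 | tert-butyl{[(2Z,4S)-2-iodo-6-methyl-4-[(triethylsilyl)oxy]hepta-2,5-dien-1-yl]oxy}diphenylsilane | CC[Si](CC)(CC)O[C@@H](C=C(C)C)/C=C(\I)CO[Si](c1ccccc1)(c1ccccc1)C(C)(C)C | intermediate
8 | 2-[(4-methoxyphenyl)methoxy]acetaldehyde | COc1ccc(COCC=O)cc1 | starting material
9 | (3Z,5S)-3-({[tert-butyl(diphenyl)silyl]oxy}methyl)-1-[(4-methoxyphenyl)methoxy]-7-methyl-5-[(triethylsilyl)oxy]octa-3,6-dien-2-ol (C2 epimers) | CC[Si](CC)(CC)O[C@@H](C=C(C)C)/C=C(CO[Si](c1ccccc1)(c1ccccc1)C(C)(C)C)\C(O)COCc1ccc(OC)cc1 | intermediate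
10 | (3Z,5S)-3-({[tert-butyl(diphenyl)silyl]oxy}methyl)-1-[(4-methoxyphenyl)methoxy]-7-methyl-5-[(triethylsilyl)oxy]octa-3,6-dien-2-one | CC[Si](CC)(CC)O[C@@H](C=C(C)C)/C=C(CO[Si](c1ccccc1)(c1ccccc1)C(C)(C)C)\C(=O)COCc1ccc(OC)cc1 | intermediate
11 | (3Z,5S)-3-({[tert-butyl(diphenyl)silyl]oxy}methyl)-1-hydroxy-7-methyl-5-[(triethylsilyl)oxy]octa-3,6-dien-2-one | CC[Si](CC)(CC)O[C@@H](C=C(C)C)/C=C(CO[Si](c1ccccc1)(c1ccccc1)C(C)(C)C)\C(=O)CO | intermediate
12 | (3Z,5S)-3-({[tert-butyl(diphenyl)silyl]oxy}methyl)-7-methyl-2-oxo-5-[(triethylsilyl)oxy]octa-3,6-dienal (key-step precursor) | CC[Si](CC)(CC)O[C@@H](C=C(C)C)/C=C(CO[Si](c1ccccc1)(c1ccccc1)C(C)(C)C)\C(=O)C=O | intermediate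
13 | (4R,5R,6R)-2-({[tert-butyl(diphenyl)silyl]oxy}methyl)-6-hydroxy-5-(prop-1-en-2-yl)-4-[(triethylsilyl)oxy]cyclohex-2-en-1-one (key-step product) | CC[Si](CC)(CC)O[C@@H]1C=C(CO[Si](c2ccccc2)(c2ccccc2)C(C)(C)C)C(=O)[C@H](O)[C@H]1C(C)=C | intermediate
14 | (4R,5R,6R)-2-({[tert-butyl(diphenyl)silyl]oxy}methyl)-6-hydroxy-5-isopropyl-4-[(triethylsilyl)oxy]cyclohex-2-en-1-one | CC[Si](CC)(CC)O[C@@H]1C=C(CO[Si](c2ccccc2)(c2ccccc2)C(C)(C)C)C(=O)[C@H](O)[C@H]1C(C)C | intermediate
15 | 2-{[tert-butyl(diphenyl)silyl]oxy}acetaldehyde | O=CCO[Si](c1ccccc1)(c1ccccc1)C(C)(C)C | starting material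
16 | ethyl 2-(triphenylphosphoranylidene)propanoate | CCOC(=O)C(C)=P(c1ccccc1)(c1ccccc1)c1ccccc1 | starting material
17 | ethyl (2E)-4-{[tert-butyl(diphenyl)silyl]oxy}-2-methylbut-2-enoate | CCOC(=O)/C(C)=C/CO[Si](c1ccccc1)(c1ccccc1)C(C)(C)C | intermediate
18 | (2E)-4-{[tert-butyl(diphenyl)silyl]oxy}-2-methylbut-2-enoic acid | OC(=O)/C(C)=C/CO[Si](c1ccccc1)(c1ccccc1)C(C)(C)C | intermediate
19 | (2E)-4-{[tert-butyl(diphenyl)silyl]oxy}-2-methylbut-2-enoic 2,4,6-trichlorobenzoic anhydride (not isolated) | O=C(OC(=O)/C(C)=C/CO[Si](c1ccccc1)(c1ccccc1)C(C)(C)C)c1c(Cl)cc(Cl)cc1Cl | intermediate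
20 | (4R,5R,6R)-2-({[tert-butyl(diphenyl)silyl]oxy}methyl)-6-{[(2E)-4-{[tert-butyl(diphenyl)silyl]oxy}-2-methylbut-2-enoyl]oxy}-5-isopropyl-4-[(triethylsilyl)oxy]cyclohex-2-en-1-one | CC[Si](CC)(CC)O[C@@H]1C=C(CO[Si](c2ccccc2)(c2ccccc2)C(C)(C)C)C(=O)[C@H](OC(=O)/C(C)=C/CO[Si](c2ccccc2)(c2ccccc2)C(C)(C)C)[C@H]1C(C)C | intermediate
21 | (4R,5S,6R)-2-({[tert-butyl(diphenyl)silyl]oxy}methyl)-6-{[(2E)-4-{[tert-butyl(diphenyl)silyl]oxy}-2-methylbut-2-enoyl]oxy}-4-hydroxy-5-isopropylcyclohex-2-en-1-one | O[C@@H]1C=C(CO[Si](c2ccccc2)(c2ccccc2)C(C)(C)C)C(=O)[C@H](OC(=O)/C(C)=C/CO[Si](c2ccccc2)(c2ccccc2)C(C)(C)C)[C@H]1C(C)C | intermediate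
22 | propanoic acid | CCC(=O)O | starting material
23 | (4S,5S,6R)-2-({[tert-butyl(diphenyl)silyl]oxy}methyl)-6-{[(2E)-4-{[tert-butyl(diphenyl)silyl]oxy}-2-methylbut-2-enoyl]oxy}-5-isopropyl-4-(propanoyloxy)cyclohex-2-en-1-one | CCC(=O)O[C@H]1C=C(CO[Si](c2ccccc2)(c2ccccc2)C(C)(C)C)C(=O)[C@H](OC(=O)/C(C)=C/CO[Si](c2ccccc2)(c2ccccc2)C(C)(C)C)[C@H]1C(C)C | intermediate
24 | (4S,5S,6R)-2-(hydroxymethyl)-6-{[(2E)-4-hydroxy-2-methylbut-2-enoyl]oxy}-5-isopropyl-4-(propanoyloxy)cyclohex-2-en-1-one | CCC(=O)O[C@H]1C=C(CO)C(=O)[C@H](OC(=O)/C(C)=C/CO)[C@H]1C(C)C | target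

Total step count: 15 (steps 10 and 11 prepare the side-chain acid).
Longest linear sequence: 13 steps (steps 1–9 and 12–15).

Steps most likely to fail

Step 8. The Lewis acid may ionise the doubly allylic silyl ether at C4, the Z-enone may isomerise so that C5 and C6 can no longer meet, or C6 may add to the wrong face of C5 (silyloxy group in the alkene plane). The fallback closes the same C5–C6 bond one oxidation level lower, by the long-established Me2AlCl-promoted carbonyl-ene cyclisation of a simple aldehyde onto a trisubstituted alkene (citronellal class), and introduces the C1 ketone afterwards. It sets out from 9. Acetylation (Ac2O, pyridine, DMAP) should give the C1 acetate of 9 F1. DDQ in buffered CH2Cl2 should then remove the benzyl ether to give the primary alcohol F2, which is oxidised without delay (Dess–Martin periodinane, pyridine) to the 2-acetoxy aldehyde F3. Me2AlCl (CH2Cl2, −78 °C) should close the ring to the cyclohexenol F4, which carries the free C6 hydroxyl, the C1 acetate and the C5 isopropenyl group. K2CO3 in MeOH should give the 1,6-diol F5, and MnO2 in CH2Cl2, which oxidises only the allylic C1 hydroxyl, brings the route back at 13.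

Step 6. DDQ may abstract hydride from the doubly allylic C4–H, or the acidic hydroquinone formed may strip the triethylsilyl group, in competition with cleavage of the benzyl ether. The fallback does not carry O6 in as an ether but introduces it by enolate oxidation. It sets out from 7. CrCl2/NiCl2 coupling with acetaldehyde should give the methyl carbinol F6, and Dess–Martin oxidation the (Z)-methyl ketone F7. Kinetic deprotonation of the methyl group with KN(SiMe3)2 (THF, −78 °C) should give the potassium enolate F8, which is hydroxylated with 2-(benzenesulfonyl)-3-phenyloxaziridine (Davis oxidation). The route is rejoined at 11.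

Step 14. The carboxylate must enter cis to the isopropyl group, so the activated alcohol may react sluggishly, ionise with loss of stereochemical fidelity, or be diverted into acyl-hydrazine by-products. The fallback replaces phosphonium activation by a sulfonate and a naked carboxylate. It sets out from 21. MsCl and Et3N (CH2Cl2, −20 °C) should give the C4 mesylate F9, which CsO2CEt with 18-crown-6 in toluene (50 °C) should displace with inversion. The route is rejoined at 23.

Further compounds
F1 | step 8 | (3Z,5S)-3-({[tert-butyl(diphenyl)silyl]oxy}methyl)-1-[(4-methoxyphenyl)methoxy]-7-methyl-5-[(triethylsilyl)oxy]octa-3,6-dien-2-yl acetate (C2 epimers) | CC[Si](CC)(CC)O[C@@H](C=C(C)C)/C=C(CO[Si](c1ccccc1)(c1ccccc1)C(C)(C)C)\C(OC(C)=O)COCc1ccc(OC)cc1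
F2 | step 8 | (3Z,5S)-3-({[tert-butyl(diphenyl)silyl]oxy}methyl)-1-hydroxy-7-methyl-5-[(triethylsilyl)oxy]octa-3,6-dien-2-yl acetate (C2 epimers) | CC[Si](CC)(CC)O[C@@H](C=C(C)C)/C=C(CO[Si](c1ccccc1)(c1ccccc1)C(C)(C)C)\C(OC(C)=O)CO
F3 | step 8 | (3Z,5S)-3-({[tert-butyl(diphenyl)silyl]oxy}methyl)-7-methyl-1-oxo-5-[(triethylsilyl)oxy]octa-3,6-dien-2-yl acetate (C2 epimers) | CC[Si](CC)(CC)O[C@@H](C=C(C)C)/C=C(CO[Si](c1ccccc1)(c1ccccc1)C(C)(C)C)\C(OC(C)=O)C=O
F4 | step 8 | (4R,5R,6R)-2-({[tert-butyl(diphenyl)silyl]oxy}methyl)-6-hydroxy-5-(prop-1-en-2-yl)-4-[(triethylsilyl)oxy]cyclohex-2-en-1-yl acetate (C1 epimers) | CC[Si](CC)(CC)O[C@@H]1C=C(CO[Si](c2ccccc2)(c2ccccc2)C(C)(C)C)C(OC(C)=O)[C@H](O)[C@H]1C(C)=C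
F5 | step 8 | (4R,5R,6R)-2-({[tert-butyl(diphenyl)silyl]oxy}methyl)-5-(prop-1-en-2-yl)-4-[(triethylsilyl)oxy]cyclohex-2-ene-1,6-diol (C1 epimers) | CC[Si](CC)(CC)O[C@@H]1C=C(CO[Si](c2ccccc2)(c2ccccc2)C(C)(C)C)C(O)[C@H](O)[C@H]1C(C)=C
F6 | step 6 | (3Z,5S)-3-({[tert-butyl(diphenyl)silyl]oxy}methyl)-7-methyl-5-[(triethylsilyl)oxy]octa-3,6-dien-2-ol (C2 epimers) | CC[Si](CC)(CC)O[C@@H](C=C(C)C)/C=C(CO[Si](c1ccccc1)(c1ccccc1)C(C)(C)C)\C(C)O
F7 | step 6 | (3Z,5S)-3-({[tert-butyl(diphenyl)silyl]oxy}methyl)-7-methyl-5-[(triethylsilyl)oxy]octa-3,6-dien-2-one | CC[Si](CC)(CC)O[C@@H](C=C(C)C)/C=C(CO[Si](c1ccccc1)(c1ccccc1)C(C)(C)C)\C(C)=O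
F8 | step 6 | potassium enolate of F7 on the methyl side (not isolated) | [K+].CC[Si](CC)(CC)O[C@@H](C=C(C)C)/C=C(CO[Si](c1ccccc1)(c1ccccc1)C(C)(C)C)\C(=C)[O-]
F9 | step 14 | (4R,5R,6R)-2-({[tert-butyl(diphenyl)silyl]oxy}methyl)-6-{[(2E)-4-{[tert-butyl(diphenyl)silyl]oxy}-2-methylbut-2-enoyl]oxy}-5-isopropyl-4-[(methanesulfonyl)oxy]cyclohex-2-en-1-one | CS(=O)(=O)O[C@@H]1C=C(CO[Si](c2ccccc2)(c2ccccc2)C(C)(C)C)C(=O)[C@H](OC(=O)/C(C)=C/CO[Si](c2ccccc2)(c2ccccc2)C(C)(C)C)[C@H]1C(C)C
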